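**Plan**

- Retrosynthesis: the aryl acetate and free phenol come from a quinone and its dimethyl ether; C3=C(CH3)2 comes from a C3 ketone and the C4–CH2 bond from a C4 enol triflate; the C11–aryl bond, the C9–C10 bond and ring B are cut together back to a hydrindane carrying an isopropenyl carbinol; the hydrindane C8–C10 bond is cut to a keto aldehyde.
- Forward: ring A is 2-methylcyclohexane-1,3-dione; a cyclopentane (C5, C6, C7, C8, C10) is closed on it, then widened to ring B (C5–C10) by insertion of C9 while the arene is attached; ring A is then dressed and the hydroquinone unmasked last.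
- Enabling feature: C9 is a quaternary carbon between C8 and the ring-fusion carbon C10 and carries exactly CH3 and ArCH2. This is the pattern formed when an isopropenyl group on a C8 carbinol is arylated at its CH2 terminus and C10 shifts to the cationic carbon; the C8 carbinol carbon ends as the ketone that becomes the C8 methyl.
- Helper group: the C10 hydroxyl (from the ring closure, absent in the target) raises the migratory aptitude of C10, then directs H2 to the β-face of C8, and is then removed by dehydration and hydrogenation.
- Stereochemistry: C5 from a catalyst-controlled desymmetrisation; C9 from the anti-selective 1,2-shift; C8 from hydroxyl-directed hydrogenation; C10 from axial H-atom transfer anti to the C5 and C9 methyls; C4 from α-face hydroboration (also the thermodynamic epimer next to the C3 ketone).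

Key step: step 9

Remark (assumptions): names use the decalin numbering of the target core (ring A = C1–C5, C10; ring B = C5–C10; C11 = benzylic CH2; β = the face of the C5 methyl); the hydrindane intermediates keep the same atom labels (five-membered ring = C5, C6, C7, C8, C10). Ar = 2,5-dimethoxy-3-methylphenyl. 4-Methoxy-2-methylphenol, [bis(acetoxy)iodo]mesitylene and (3-ethoxy-3-oxopropyl)zinc bromide solution are taken as commercial.

**Step 1**
Reactants: 1 4-methoxy-2-methylphenol
Product: 2 2-bromo-4-methoxy-6-methylphenol
Conditions: NBS (1.0 equiv), MeCN, 0 °C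
Reagents that add atoms: N-bromosuccinimide O=C1CCC(=O)N1Br
Why: Electrophilic aromatic bromination; the free phenol directs to its only open ortho position (para is blocked by OMe), which becomes the ring carbon that later carries the benzylic CH2.

**Step 2**
Reactants: 2 2-bromo-4-methoxy-6-methylphenol
Product: 3 1-bromo-2,5-dimethoxy-3-methylbenzene
Conditions: MeI, K2CO3, acetone, reflux
Reagents that add atoms: iodomethane CI
Why: Williamson O-methylation (SN2); the hydroquinone is carried as its dimethyl ether, which is inert to all organometallic steps and is removed oxidatively at the end.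

**Step 3**
Reactants: 3 1-bromo-2,5-dimethoxy-3-methylbenzene
Product: 5 (2,5-dimethoxy-3-methylphenyl)boronic acid, via aryllithium 4 (not isolated)
Conditions: n-BuLi, THF, −78 °C; B(OiPr)3; then 1 M HCl
Reagents that add atoms: n-butyllithium [Li]CCCC; triisopropyl borate CC(C)OB(OC(C)C)OC(C)C; water O
Why: Bromine–lithium exchange, borylation of the aryllithium and hydrolysis should give the boronic acid regiospecifically.

**Step 4**
Reactants: 5 (2,5-dimethoxy-3-methylphenyl)boronic acid
Product: 6 (2,5-dimethoxy-3-methylphenyl)(2,4,6-trimethylphenyl)iodonium trifluoromethanesulfonate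
Conditions: MesI(OAc)2, TfOH, CH2Cl2, −30 → 0 °C
Reagents that add atoms: [bis(acetoxy)iodo]mesitylene CC(=O)OI(OC(C)=O)c1c(C)cc(C)cc1C; trifluoromethanesulfonic acid OS(=O)(=O)C(F)(F)F
Why: Regiospecific ipso-substitution of the C–B bond by the iodine(III) electrophile (diaryliodonium synthesis from an arylboronic acid); the mesityl group serves as the ligand that is not transferred later.

**Step 5**
Reactants: 7 2-methylcyclohexane-1,3-dione; 8 acrolein
Product: 9 3-(1-methyl-2,6-dioxocyclohexyl)propanal
Conditions: H2O, rt
Reagents that add atoms: none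
Why: Michael addition of the cyclic 1,3-dione through C2 creates the prochiral quaternary carbon (future C5) and the three-carbon tether (C6, C7, C8).

**Step 6**
Reactants: 9 3-(1-methyl-2,6-dioxocyclohexyl)propanal
Product: 10 (3aR,7aS)-7a-hydroxy-3a-methylhexahydro-1H-indene-1,4(2H)-dione (cis-fused ketol: C5 β-CH3, C10 β-OH, ketones at C8 and C4)
Conditions: chiral aminoindanol-derived N-C6F5 triazolium tetrafluoroborate (10 mol %, the enantiomer that delivers the (3aR,7aS)-ketol), Et3N (10 mol %), CH2Cl2, rt
Reagents that add atoms: none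
Why: Intramolecular crossed benzoin reaction under N-heterocyclic carbene catalysis; the acyl anion equivalent of the aldehyde adds to one of the two enantiotopic ring carbonyls (desymmetrisation, catalyst control), which sets C5, and the five-membered ring can only close cis, which places the new C10 hydroxyl on the face of the C5 methyl.

**Step 7**
Reactants: 10 cis-fused ketol
Product: 11 C4 ethylene ketal of 10 (C8 ketone, C10 β-OH and C5 β-CH3 unchanged)
Conditions: 2-ethyl-2-methyl-1,3-dioxolane, ethylene glycol (cat.), TsOH·H2O (cat.), rt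
Reagents that add atoms: 2-ethyl-2-methyl-1,3-dioxolane CCC1(C)OCCO1
Why: Acid-catalysed transketalisation should be selective for the cyclohexanone carbonyl, because a cyclopentanone carbonyl flanked by a fully substituted carbinol carbon ketalises far more slowly.

**Step 8**
Reactants: 11 C4 ethylene ketal of the ketol
Product: 12 8β-isopropenyl-8α,10β-diol (cis-fused hydrindane, C4 ethylene ketal, C5 β-CH3)
Conditions: isopropenylmagnesium bromide (3 equiv), CeCl3 (3 equiv), THF, −78 → 0 °C; aq. NH4Cl
Reagents that add atoms: isopropenylmagnesium bromide CC(=C)[Mg]Br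
Why: Organocerium 1,2-addition to the hindered, enolisable α-hydroxy ketone; the reagent should enter from the convex β-face of the cis-fused bicycle, anti to the cyclohexane ring and its dioxolane, so that the isopropenyl group is cis to the C10 hydroxyl (this C8 carbinol centre is transient and becomes a carbonyl in step 9).

**Step 9**
Reactants: 12 8β-isopropenyl-8α,10β-diol; 6 aryl(mesityl)iodonium triflate
Product: 13 β-hydroxy ketone (cis-fused decalin: C4 ethylene ketal, C5 β-CH3, C8 ketone, C9 β-CH3 and α-CH2Ar, C10 β-OH)
Conditions: 6 (1.3 equiv), Cu(OTf)2 (10 mol %), bis(oxazoline) ligand of matched sense (12 mol %), 2,6-di-tert-butylpyridine (1.5 equiv), CH2Cl2, rt; aq. NaHCO3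
Reagents that add atoms: none
Why: Proposed new method: Cu(I) formed in situ is oxidised by the iodonium salt to an electrophilic aryl–Cu(III) species that transfers the aryl group to the CH2 terminus of the isopropenyl π-bond, and the tertiary cation developing at C9 is quenched by a 1,2-shift of the C8–C10 bond with C8 becoming the carbonyl carbon, so that the aryl–C11 bond, the C9 quaternary centre, ring B and the C8 ketone arise in one event. The closest known reaction type is the copper-catalysed arylation-driven semipinacol rearrangement of tertiary allylic alcohols with diaryliodonium salts (related: arylpalladium-induced ring expansion of 1-isopropenylcyclobutanols to 2-benzyl-2-methylcyclopentanones); new here are the unstrained cyclopentane-1,2-diol and the unactivated 1,1-disubstituted alkene. The six-membered ring is not closed by a cyclisation but by a suprafacial [1,2]-alkyl shift that inserts C9 between C8 and C10 (ring expansion 5 → 6), with retention at the migrating C10. The new stereocentre C9 is set by anti addition across the alkene: the aryl–copper unit, associated with the C8 hydroxyl, attacks the CH2 terminus held syn to that hydroxyl while C10 bonds to the opposite face, and since the substituent next to the C8 oxygen ends on the face that oxygen occupied (α), CH2Ar becomes α and CH3 β; the chiral ligand is chosen to reinforce this sense. The step needs migration of C10 and not of C7, and C-arylation followed by the shift and not O-arylation or proton loss to an allyl arene; the oxygen-bearing, fully substituted C10 has by far the higher migratory aptitude, the hindered tertiary hydroxyls are poor nucleophiles under buffering by the hindered pyridine, and the hydroxyl push makes the shift faster than elimination.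

**Step 10**
Reactants: 13 β-hydroxy ketone
Product: 14 8-methylene compound (C8=CH2; otherwise as 13)
Conditions: Zn, CH2Br2, TiCl4, THF/CH2Cl2, 0 °C → rt
Reagents that add atoms: dibromomethane BrCBr
Why: Takai–Lombardo methylenation is non-basic, so the hindered β-hydroxy ketone should be methylenated without retro-aldol cleavage of the C9–C10 bond, which an ylide base would provoke.

**Step 11**
Reactants: 14 8-methylene compound
Product: 15 8α-methyl-10β-ol (cis-fused decalin: C4 ethylene ketal, 5β-CH3, 8α-CH3, 9β-CH3, 9α-CH2Ar, 10β-OH)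
Conditions: [Ir(cod)(PCy3)(py)]PF6 (5 mol %), H2 (1 atm), CH2Cl2, rt
Reagents that add atoms: none
Why: Hydroxyl-directed homogeneous hydrogenation; iridium bound to the tertiary 10β-hydroxyl delivers H2 to the β-face of the C8 methylene, which sets C8 with its methyl α (trans to the C9 methyl), the epimer that undirected hydrogenation from the open α-face would not give.

**Step 12**
Reactants: 15 8α-methyl-10β-ol
Product: 16 Δ1(10)-alkene (C1=C10; C4 ethylene ketal, 5β-CH3, 8α-CH3, 9β-CH3, 9α-CH2Ar)
Conditions: Burgess reagent, toluene, 70 °C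
Reagents that add atoms: none
Why: Burgess dehydration (syn elimination of the sulfamate ester) removes the helper hydroxyl; C5 and C9 are quaternary, so only the C1 hydrogens are available and only the C1=C10 alkene can form.

**Step 13**
Reactants: 16 Δ1(10)-alkene
Product: 18 trans-fused C4 ketone (10α-H; 5β-CH3, 8α-CH3, 9β-CH3, 9α-CH2Ar), via saturated ketal 17 (not isolated)
Conditions: Mn(dpm)3 (10 mol %), PhSiH3, t-BuOOH, i-PrOH, rt; then 2 M HCl, THF, rt
Reagents that add atoms: water O
Why: Metal-hydride hydrogen-atom-transfer hydrogenation (Mukaiyama-type radical hydrogenation) of the hindered trisubstituted alkene; the tertiary C10 radical should take up hydrogen axially on the α-face because the β-face is closed by the two flanking axial methyls at C5 and C9, which gives the trans ring fusion, and aqueous acid then hydrolyses the ketal.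

**Step 14**
Reactants: 18 trans-fused C4 ketone
Product: 19 C3=C4 enol triflate (4-OTf)
Conditions: KHMDS, THF, −78 °C; PhNTf2; aq. NH4Cl
Reagents that add atoms: N-phenylbis(trifluoromethanesulfonimide) FC(F)(F)S(=O)(=O)N(c1ccccc1)S(=O)(=O)C(F)(F)F
Why: O-Triflation of the potassium enolate; C5 is quaternary, so enolisation is possible only towards C3 and the alkene position is unambiguous.

**Step 15**
Reactants: 19 C3=C4 enol triflate
Product: 20 ethyl 3-(Δ3-decalin-4-yl)propanoate (C3=C4 alkene carrying the CH2CH2CO2Et chain at C4)
Conditions: BrZnCH2CH2CO2Et (2 equiv), Pd(dppf)Cl2 (5 mol %), THF/DMA, 50 °C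
Reagents that add atoms: (3-ethoxy-3-oxopropyl)zinc bromide CCOC(=O)CC[Zn]Br
Why: Negishi cross-coupling of the alkenyl triflate with the zinc homoenolate installs the complete three-carbon acid chain at C4 in its final oxidation state.

**Step 16**
Reactants: 20 Δ3-alkene ester
Product: 22 3α-hydroxy ester (4α-H and 4β-CH2CH2CO2Et), via alkylborane 21 (not isolated)
Conditions: BH3·THF (1.2 equiv), THF, 0 °C → rt; then NaOH, H2O2, 0 °C
Reagents that add atoms: borane–tetrahydrofuran B.C1CCOC1; hydrogen peroxide OO
Why: Hydroboration–oxidation; syn, anti-Markovnikov addition on the α-face (anti to the axial C5 methyl) puts hydrogen on C4 from below, which sets C4 with the chain β, and oxygen on C3; the ester reacts with borane much more slowly than the alkene.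

**Step 17**
Reactants: 22 3α-hydroxy ester
Product: 23 3-keto ester (4β-CH2CH2CO2Et)
Conditions: Dess–Martin periodinane, NaHCO3, CH2Cl2, rt
Reagents that add atoms: none
Why: Dess–Martin oxidation to the C3 ketone; the C4 chain is equatorial, the thermodynamically preferred epimer, so enolisation cannot erode C4.

**Step 18**
Reactants: 23 3-keto ester
Product: 24 3-isopropylidene ethyl ester (C3=C(CH3)2)
Conditions: TiCl4, Zn, pyridine, THF, reflux; acetone (10 equiv)
Reagents that add atoms: acetone CC(C)=O
Why: McMurry reductive cross-coupling with excess acetone (low-valent titanium) converts the carbonyl directly into the tetrasubstituted exocyclic alkene with no regiochemical ambiguity; an ester reacts far more slowly than a ketone under these conditions.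

**Step 19**
Reactants: 24 3-isopropylidene ethyl ester
Product: 25 3-isopropylidene acid (arene still as dimethyl ether)
Conditions: LiOH, THF/MeOH/H2O, rt; then 1 M HCl
Reagents that add atoms: lithium hydroxide [Li+].[OH-]
Why: Saponification of the ethyl ester; it is done before the arene is unmasked because the aryl acetate of the target would not survive hydroxide.

**Step 20**
Reactants: 25 3-isopropylidene acid
Product: 26 quinone acid (2-methyl-6-alkyl-1,4-benzoquinone)
Conditions: CAN (2.5 equiv), MeCN/H2O, 0 °C
Reagents that add atoms: water O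
Why: Oxidative demethylation of the 1,4-dimethoxyarene by cerium(IV) (arene radical cation, attack of water, loss of methanol) should give the p-benzoquinone while the alkene and the acid stay untouched at 0 °C.

**Step 21**
Reactants: 26 quinone acid
Product: 28 CNP0144688.1 (target), via hydroquinone 27 (not isolated)
Conditions: Na2S2O4, Et2O/H2O, rt; then Ac2O (1.05 equiv), pyridine, CH2Cl2, 0 °C; aqueous work-up
Reagents that add atoms: acetic anhydride CC(=O)OC(C)=O
Why: Dithionite reduction to the hydroquinone, then chemoselective O-acetylation of the unhindered phenol (flanked by two ring hydrogens) with one equivalent of anhydride; the other phenol lies between the methyl and the neopentyl-type CH2 and should react far more slowly, and any mixed anhydride of the acid is hydrolysed on work-up.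

**Compound list**

1 | 4-methoxy-2-methylphenol | COc1ccc(O)c(C)c1 | starting material
2 | 2-bromo-4-methoxy-6-methylphenol | COc1cc(C)c(O)c(Br)c1 | intermediate
3 | 1-bromo-2,5-dimethoxy-3-methylbenzene | COc1cc(C)c(OC)c(Br)c1 | intermediate
4 | (2,5-dimethoxy-3-methylphenyl)lithium | COc1cc(C)c(OC)c([Li])c1 | intermediate
5 | (2,5-dimethoxy-3-methylphenyl)boronic acid | COc1cc(C)c(OC)c(B(O)O)c1 | intermediate
6 | (2,5-dimethoxy-3-methylphenyl)(2,4,6-trimethylphenyl)iodonium trifluoromethanesulfonate | COc1cc(C)c(OC)c([I+]c2c(C)cc(C)cc2C)c1.[O-]S(=O)(=O)C(F)(F)F | intermediate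
7 | 2-methylcyclohexane-1,3-dione | CC1C(=O)CCCC1=O | starting material
8 | acrolein | C=CC=O | starting material
9 | 3-(1-methyl-2,6-dioxocyclohexyl)propanal | O=CCCC1(C)C(=O)CCCC1=O | intermediate
10 | (3aR,7aS)-7a-hydroxy-3a-methylhexahydro-1H-indene-1,4(2H)-dione (cis-fused ketol) | O=C1CC[C@@]2(C)C(=O)CCC[C@@]12O | intermediate
11 | C4 ethylene ketal of 10 | O=C1CC[C@@]2(C)C3(OCCO3)CCC[C@@]12O | intermediate
12 | 8β-isopropenyl-8α,10β-diol, C4 ethylene ketal (cis-fused hydrindane) | C=C(C)[C@]1(O)CC[C@@]2(C)C3(OCCO3)CCC[C@@]12O | intermediate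
13 | β-hydroxy ketone: cis-fused decalin, C4 ketal, 5β-CH3, 8-oxo, 9β-CH3, 9α-CH2Ar, 10β-OH | COc1cc(C)c(OC)c(C[C@]2(C)[C@]3(O)CCCC4(OCCO4)[C@]3(C)CCC2=O)c1 | intermediate
14 | 8-methylene analogue of 13 | COc1cc(C)c(OC)c(C[C@]2(C)[C@]3(O)CCCC4(OCCO4)[C@]3(C)CCC2=C)c1 | intermediate
15 | 8α-methyl-10β-ol (C4 ketal, 5β-CH3, 9β-CH3, 9α-CH2Ar) | COc1cc(C)c(OC)c(C[C@]2(C)[C@]3(O)CCCC4(OCCO4)[C@]3(C)CC[C@@H]2C)c1 | intermediate
16 | Δ1(10)-alkene, C4 ketal | COc1cc(C)c(OC)c(C[C@]2(C)C3=CCCC4(OCCO4)[C@]3(C)CC[C@@H]2C)c1 | intermediate
17 | trans-fused saturated ketal (10α-H) | COc1cc(C)c(OC)c(C[C@]2(C)[C@H]3CCCC4(OCCO4)[C@]3(C)CC[C@@H]2C)c1 | intermediate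
18 | trans-fused C4 ketone (10α-H, 5β-CH3, 8α-CH3, 9β-CH3, 9α-CH2Ar) | COc1cc(C)c(OC)c(C[C@]2(C)[C@H]3CCCC(=O)[C@]3(C)CC[C@@H]2C)c1 | intermediate
19 | C3=C4 enol triflate | COc1cc(C)c(OC)c(C[C@]2(C)[C@H]3CCC=C(OS(=O)(=O)C(F)(F)F)[C@]3(C)CC[C@@H]2C)c1 | intermediate
20 | ethyl 3-(Δ3-decalin-4-yl)propanoate | COc1cc(C)c(OC)c(C[C@]2(C)[C@H]3CCC=C(CCC(=O)OCC)[C@]3(C)CC[C@@H]2C)c1 | intermediate
21 | 3α-boryl ester (alkylborane) | COc1cc(C)c(OC)c(C[C@]2(C)[C@H]3CC[C@H](B)[C@@H](CCC(=O)OCC)[C@]3(C)CC[C@@H]2C)c1 | intermediate
22 | 3α-hydroxy ester (4β-chain) | COc1cc(C)c(OC)c(C[C@]2(C)[C@H]3CC[C@H](O)[C@@H](CCC(=O)OCC)[C@]3(C)CC[C@@H]2C)c1 | intermediate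
23 | 3-keto ester (4β-chain) | COc1cc(C)c(OC)c(C[C@]2(C)[C@H]3CCC(=O)[C@@H](CCC(=O)OCC)[C@]3(C)CC[C@@H]2C)c1 | intermediate
24 | 3-isopropylidene ethyl ester | COc1cc(C)c(OC)c(C[C@]2(C)[C@H]3CCC(=C(C)C)[C@@H](CCC(=O)OCC)[C@]3(C)CC[C@@H]2C)c1 | intermediate
25 | 3-isopropylidene acid, hydroquinone dimethyl ether | COc1cc(C)c(OC)c(C[C@]2(C)[C@H]3CCC(=C(C)C)[C@@H](CCC(=O)O)[C@]3(C)CC[C@@H]2C)c1 | intermediate
26 | quinone acid | O=C1C=C(C)C(=O)C(C[C@]2(C)[C@H]3CCC(=C(C)C)[C@@H](CCC(=O)O)[C@]3(C)CC[C@@H]2C)=C1 | intermediate
27 | hydroquinone acid | Oc1cc(C)c(O)c(C[C@]2(C)[C@H]3CCC(=C(C)C)[C@@H](CCC(=O)O)[C@]3(C)CC[C@@H]2C)c1 | intermediate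
28 | CNP0144688.1 | CC(=O)Oc1cc(C)c(O)c(C[C@]2(C)[C@H]3CCC(=C(C)C)[C@@H](CCC(=O)O)[C@]3(C)CC[C@@H]2C)c1 | target

**Step count:** 21 steps in total. Longest linear sequence: 17 steps (steps 5–21); the arene branch (steps 1–4) joins at step 9.

**Steps most likely to fail**

Step 9 (proposed method). The cation at C9 may lose a proton to give an allyl arene or be trapped as an epoxide instead of undergoing the shift. Aryl transfer from the electron-rich iodonium salt may be slow. The shift may also occur on the wrong face of C9, since the facial outcome depends on the C8 carbinol configuration set in step 8. Fallback with known chemistry, setting out from 12 and returning at 13: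
- hydroxyl-directed epoxidation of the isopropenyl group (VO(acac)2, t-BuOOH) should give the epoxy diol F1;
- BF3·OEt2 at −78 °C should trigger the semipinacol rearrangement of the 2,3-epoxy alcohol, in which C10 migrates with inversion at C9, to the hydroxymethyl ketone F2;
- Dess–Martin oxidation gives the keto aldehyde F3;
- aryllithium 4 adds to the aldehyde at −78 °C to give the benzylic alcohol F4;
- thiocarbonyldiimidazole converts it to the thiocarbonylimidazolide F5, and Bu3SnH/AIBN (Barton–McCombie deoxygenation) then gives 13.

Step 13. Hydrogen-atom transfer to the C10 radical may occur on the β-face, because the axial C8 methyl partly shields the α-face; this poor facial selectivity would give the cis-fused decalin. Fallback, setting out from 16 and returning at 22: the alkene is kept and the ring fusion is set later by a directed hydrogenation.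
- aqueous HCl hydrolyses the ketal to the Δ1(10) ketone F6;
- KHMDS/PhNTf2 gives the dienyl triflate F7;
- Negishi coupling with the zinc homoenolate gives the diene ester F8;
- BH3·THF then NaOH/H2O2 hydroborates the less hindered C3=C4 alkene on the α-face to the homoallylic alcohol F9;
- the 3α-hydroxyl of F9 then directs hydrogenation with [Ir(cod)(PCy3)(py)]PF6 to the α-face of the C1=C10 alkene, which gives 22.

Step 18. The hindered, α-branched ketone may be reduced or pinacolised instead of cross-coupling with acetone, and the ester may be attacked by low-valent titanium. Fallback, setting out from 23 and returning at 24: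
- the dianion of isobutyric acid (LDA, 2 equiv, THF, −78 °C) adds to the C3 ketone to give the β-hydroxy acid F10;
- PhSO2Cl/pyridine closes the spiro β-lactone F11;
- thermolysis at 140–160 °C extrudes CO2 by syn elimination to give the tetrasubstituted alkene 24.

**Further compounds**

F1 | step 9 | epoxy diol (epoxide of the isopropenyl group of 12) | C[C@@]1(CO1)[C@]2(O)CC[C@@]3(C)C4(OCCO4)CCC[C@@]23O
F2 | step 9 | hydroxymethyl ketone (9α-CH2OH, 9β-CH3, 8-oxo, 10β-OH, C4 ketal) | OC[C@]2(C)[C@]3(O)CCCC4(OCCO4)[C@]3(C)CCC2=O
F3 | step 9 | keto aldehyde (9α-CHO) | O=C[C@]2(C)[C@]3(O)CCCC4(OCCO4)[C@]3(C)CCC2=O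
F4 | step 9 | benzylic alcohol (C11-OH, mixture of C11 epimers) | COc1cc(C)c(OC)c(C(O)[C@]2(C)[C@]3(O)CCCC4(OCCO4)[C@]3(C)CCC2=O)c1
F5 | step 9 | thiocarbonylimidazolide of F4 | COc1cc(C)c(OC)c(C(OC(=S)n2ccnc2)[C@]3(C)[C@]4(O)CCCC5(OCCO5)[C@]4(C)CCC3=O)c1
F6 | step 13 | Δ1(10) C4 ketone | COc1cc(C)c(OC)c(C[C@]2(C)C3=CCCC(=O)[C@]3(C)CC[C@@H]2C)c1
F7 | step 13 | dienyl triflate (C1=C10, C3=C4-OTf) | COc1cc(C)c(OC)c(C[C@]2(C)C3=CCC=C(OS(=O)(=O)C(F)(F)F)[C@]3(C)CC[C@@H]2C)c1
F8 | step 13 | diene ester (C1=C10, C3=C4 with CH2CH2CO2Et at C4) | COc1cc(C)c(OC)c(C[C@]2(C)C3=CCC=C(CCC(=O)OCC)[C@]3(C)CC[C@@H]2C)c1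
F9 | step 13 | homoallylic alcohol (3α-OH, 4β-chain, C1=C10) | COc1cc(C)c(OC)c(C[C@]2(C)C3=CC[C@H](O)[C@@H](CCC(=O)OCC)[C@]3(C)CC[C@@H]2C)c1
F10 | step 18 | β-hydroxy acid (C3 carbinol with C(CH3)2CO2H, mixture at C3) | COc1cc(C)c(OC)c(C[C@]2(C)[C@H]3CCC(O)(C(C)(C)C(=O)O)[C@@H](CCC(=O)OCC)[C@]3(C)CC[C@@H]2C)c1
F11 | step 18 | spiro β-lactone at C3 | COc1cc(C)c(OC)c(C[C@]2(C)[C@H]3CCC4(OC(=O)C4(C)C)[C@@H](CCC(=O)OCC)[C@]3(C)CC[C@@H]2C)c1
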